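**Remarks.** Primed locants refer to the spiroketal (O1', C2'–C4', spiro C5', O6', C7'–C9'; ring A = O1'/C2'–C5', ring B = C5'/O6'/C7'–C9'), unprimed locants to the phthalide. The chain terminus is carried as a primary chloride instead of a protected alcohol: it is inert up to the spirocyclisation and is exchanged directly for the iodide needed for fragment union.

## Analysis of the target

The molecule is a 3-alkyl-5,7-dimethoxyphthalide (benzene fused to a γ-lactone, the C1 carbonyl flanked by the C7 methoxy group) linked by six unbranched methylenes to C2' of a 1,6-dioxaspiro[4.4]nonane that carries a methyl group at C7'. It has four stereocentres: C3 (R), C2' (R), C5' (S) and C7' (R). C3 is six methylenes from the nearest other centre, so no relay is possible and it must be set by a catalyst. C2' and C7' flank the spiro carbon, and in the target both alkyl groups lie trans to the oxygen of the other ring. The spiro centre is the hard part: two five-membered rings give no decisive anomeric preference, the two C5' epimers are close in energy, and any protic or Lewis acid can interconvert them. The phthalide is opened by hydroxide or alkoxide, its benzylic C3–O bond is at risk under hydrogenolysis, and the dimethoxyarene is readily halogenated by electrophilic iodine or bromine. The plan rests on one feature: in a ring-A tetrahydrofuran bearing a 3-hydroxybutyl chain at C5', the C5'–H bond is α to O1' and exactly 1,5 to the C7' oxygen. The O6'–C5' bond can therefore be made by C–H oxidation, closing ring B at the spiro carbon without a C5' carbonyl in the substrate.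

## Retrosynthetic reasoning

**Lactone C1–O2 and C3–CH2.** Target 21 is opened to hydroxy ester 20 and cut between C3 and the first chain methylene, giving iodide 14 (used as zinc reagents 18 and 19) and formyl ester 17. This is the only cut that separates the two stereochemical domains, joins two fragments of similar size, and lets a chiral catalyst set C3. It also brings the arene in last, after the iodine chemistry it would not survive. The forward step must transfer a primary alkyl group from zinc to the Re face of 17; the lactone then closes by itself on the neighbouring ester.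

**Chain terminus.** Iodide 14 comes from chloride 13 by halide exchange. The chloride needs no protection and deprotection steps and tolerates low-temperature organomagnesium chemistry, Lewis acid, palladium oxidation, an enzyme and radicals.

**O6'–C5' (key disconnection).** Cutting this bond in 13 leaves carbinol 10, a plain 2,5-disubstituted tetrahydrofuran. It is cut here because C5' then need not exist as a defined stereocentre in any precursor: both C5' epimers of 10 converge once the carbon becomes planar. The forward reaction has to abstract the C5' hydrogen selectively, oxidise the radical to the oxocarbenium ion 12, and bond O6' to the correct face.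

**C7' carbinol.** Alcohol 10 is traced to methyl ketone 9 and this to terminal alkene 8. A vinyl group is the cheapest latent methyl carbinol, and with C5' at the ether level there is no second carbonyl to differentiate. The forward steps are a Markovnikov alkene oxidation and a catalyst-controlled hydride delivery that ignores the distant ring.

**C5'–C9'.** Alkene 8 is cut at C5'–C9' to lactone 5 and the butenyl Grignard reagent 6, through hemiketal 7. The lactone carbonyl carbon is the natural electrophile for attaching the side chain. It stays at the hemiketal level for one step only and is reduced before C7' is oxygenated, so a keto diol never has to be made or handled.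

**C2' stereocentre.** Lactone 5 is cut between its exocyclic methylene and the rest of the chain, giving the chiral-pool tosylate 2 and bromochloride 1 (as Grignard reagent 3 and cuprate 4). C2' is bought, not made, and is not touched in the coupling.

**Arene fragment.** Aldehyde 17 is traced through benzylic bromide 16 to toluate 15, which already has the correct oxygenation pattern; only the methyl group needs to be raised to the aldehyde level.

## Alternatives that were turned down

**Alternative 1:** Both spiroketal C–O bonds (O6'–C5' and O1'–C2') are disconnected to the acyclic keto allylic diol A2, with a C5' ketone, the C7' carbinol and an (E)-allylic alcohol on the two chain carbons next to C2'. In the forward step PdCl2(MeCN)2 promotes hemiketalisation by the C7' hydroxyl, and the hemiketal oxygen then adds to C2' with loss of the allylic hydroxyl, giving vinyl spiroketal A1.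
- For: two rings and two C–O bonds form in one operation, and C2' is fixed by 1,3-transfer from the allylic carbinol. On bonds per step it is stronger than the chosen plan.
- Against: the target chain is saturated, so the new alkene must be hydrogenated next to a benzylic lactone C–O bond. The allylic carbinol is a stereocentre made only to be destroyed. A2 needs three differentiated oxygen functions on one long chain that already carries the phthalide. C5' is no better controlled, because the Lewis-acidic metal equilibrates a 5,5-spiroketal.
- Comparison: the chosen route takes each permanent stereocentre from a cheap source, wastes none, and needs no reduction after the spiroketal exists.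

**Alternative 2:** The benzene ring is disconnected at C4–C3a and C7–C7a to ynoate A4, which already carries the spiroketal and the C3 carbinol, and the silyloxy diene A5. Cycloaddition, aromatisation by loss of one C7 oxygen substituent, and lactonisation of the C3 hydroxyl onto the ester give phenol A3; O-methylation would then give 21.
- For: the oxygenation pattern follows from the polarity of the two partners. C3 would come from alkynylation of an aliphatic aldehyde, which is at least as dependable as the aryl aldehyde alkylation used here.
- Against: aromatisation needs heat and acid or fluoride, under which the already separated C5' centre can equilibrate. A5 is moisture-sensitive, and a methylation step is added at the end.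
- Comparison: the chain must first be turned into an aldehyde and then an ynoate, so the sequence after 13 is longer. De novo arene construction buys nothing here, because 15 already has the right pattern.

**Alternative 3:** The C5'–C9' bond of ring B is disconnected to diazoketone A7, a trans-2-alkoxytetrahydrofuran whose acetal oxygen is the future O6'. Rh2(OAc)4 generates a carbenoid at C9' that inserts into the anomeric C5'–H bond with retention, giving the 8'-oxo spiroketal A6.
- For: this is the only plan that transfers a defined configuration to the spiro carbon stereospecifically. On control of C5' it is in principle stronger than the chosen strategy.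
- Against: the target has no C8' carbonyl, so a deoxygenation sequence follows. While the ketone is present, C7' is enolisable and the spiroketal can open by β-elimination of O1', which would undo the transfer. The carbenoid can also form oxonium ylides with O1' or O6'. The trans acetal must itself be obtained pure.
- Comparison: the chosen route accepts a separation at C5' but has no functional group to remove afterwards, no diazo compound, and robust intermediates; the unwanted epimer can be recycled.

Key step: step 6

## Route

Assumption: compounds 8–11 are drawn with the 2',5'-cis ring A expected from step 3; any trans isomer is carried along, because C5' is flattened in step 6.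

Assumption: the sense of induction in step 10 is taken from simple aryl aldehydes, where the (1R,2R) bis(sulfonamide) leads to Si-face alkyl transfer; the (1S,2S) ligand is therefore used for the (R) centre at C3.

Step 1
Reactants: 1 1-bromo-5-chloropentane; 2 [(2S)-5-oxooxolan-2-yl]methyl 4-methylbenzenesulfonate
Product: 5 (5R)-5-(6-chlorohexyl)oxolan-2-one, via 5-chloropentylmagnesium bromide 3 (not isolated), via bromomagnesium bis(5-chloropentyl)cuprate 4 (not isolated)
Conditions: 1, Mg, THF, 30 °C; CuI (0.5 equiv per 3), −40 °C; 2, −40 to −20 °C; aq. NH4Cl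
Reagents that add atoms: none
Why: Copper-mediated sp3–sp3 coupling: magnesium inserts only into the C–Br bond of 1, and homocuprate 4 displaces the primary tosylate by SN2 faster than it adds to the lactone carbonyl at low temperature. The stereocentre of 2 takes no part; its descriptor changes from S to R only because the substituent priorities change.

Step 2
Reactants: 5 (5R)-5-(6-chlorohexyl)oxolan-2-one; 6 but-3-en-1-ylmagnesium bromide (THF solution)
Product: 7 (5R)-2-(but-3-en-1-yl)-5-(6-chlorohexyl)oxolan-2-ol (mixture of C2 anomers, in equilibrium with the open hydroxy ketone)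
Conditions: 6 (1.1 equiv), THF, −78 °C; aq. NH4Cl at −78 °C
Reagents that add atoms: none
Why: Grignard addition to a γ-lactone: at −78 °C the magnesium hemiketal alkoxide persists until quench, which holds back a second addition. The primary chloride is inert to the Grignard reagent at this temperature.

Step 3
Reactants: 7 (5R)-2-(but-3-en-1-yl)-5-(6-chlorohexyl)oxolan-2-ol
Product: 8 (2S,5R)-2-(but-3-en-1-yl)-5-(6-chlorohexyl)oxolane (2,5-cis)
Conditions: Et3SiH, BF3·OEt2, CH2Cl2, −78 °C
Reagents that add atoms: none
Why: Reductive deoxygenation of a hemiketal (ionic hydrogenation): BF3 ionises 7 to the ring oxocarbenium ion and the silane delivers hydride to C5'. Inside attack on the envelope is expected to favour the 2',5'-cis ether; a minor trans isomer is not removed because C5' becomes planar again in step 6.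

Step 4
Reactants: 8 (2S,5R)-2-(but-3-en-1-yl)-5-(6-chlorohexyl)oxolane
Product: 9 4-[(2R,5R)-5-(6-chlorohexyl)oxolan-2-yl]butan-2-one
Conditions: PdCl2 (10 mol%), CuCl, O2 (1 atm), DMF/H2O 7:1, 25 °C
Reagents that add atoms: water, O
Why: Tsuji–Wacker oxidation: hydroxypalladation puts oxygen on the internal alkene carbon, β-hydride elimination and tautomerisation give the methyl ketone, and CuCl/O2 returns palladium to the divalent state. The ring oxygen is too far from the alkene to redirect the addition.

Step 5
Reactants: 9 4-[(2R,5R)-5-(6-chlorohexyl)oxolan-2-yl]butan-2-one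
Product: 10 (2R)-4-[(2S,5R)-5-(6-chlorohexyl)oxolan-2-yl]butan-2-ol
Conditions: (R)-selective ketoreductase (Lactobacillus-type alcohol dehydrogenase), NADP+ (cat.), MgCl2 (1 mM), iPrOH (10% v/v), phosphate buffer pH 7, 30 °C
Reagents that add atoms: none
Why: Enzymatic ketone reduction: the nicotinamide cofactor delivers hydride to one face of the methyl ketone, with propan-2-ol recycling the cofactor. An enzyme of this type binds methyl in its small pocket and gives the (R)-carbinol, so C7' is set by the catalyst and not by the distant ring.

Step 6
Reactants: 10 (2R)-4-[(2S,5R)-5-(6-chlorohexyl)oxolan-2-yl]butan-2-ol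
Product: 13 (2R,5S,7R)-2-(6-chlorohexyl)-7-methyl-1,6-dioxaspiro[4.4]nonane, via C7' alkyl hypoiodite 11 (not isolated), via C5' oxocarbenium ion 12 (not isolated)
Conditions: PhI(OAc)2 (1.5 equiv), I2 (1.0 equiv), NaHCO3 (solid), cyclohexane/CH2Cl2, visible light (tungsten lamp), 20 °C
Reagents that add atoms: none
Why: PhI(OAc)2 and I2 form acetyl hypoiodite, which turns the C7' hydroxyl of 10 into hypoiodite 11, and visible light cleaves the weak O–I bond to the alkoxy radical. Through a six-membered transition state this radical takes the hydrogen from C5', the only C–H bond that is both 1,5-disposed and weakened by an adjacent oxygen (O1'), so site selectivity is secured by the chain length and the ether oxygen; β-scission would give only a primary or methyl radical and is slower. The C5' radical is trapped by iodine and the α-iodo ether ionises (or the radical is oxidised directly) to oxocarbenium ion 12. The C7' oxygen then adds to C5' in a 5-exo-trig closure, the C5'=O1' bond staying outside the new ring, which forms O6'–C5' and ring B; loss of a proton gives 13 and the HI released is reoxidised by the trivalent iodine reagent, so the buffered medium stays non-acidic. The closest known reaction type is the hypoiodite-mediated alkoxy-radical 1,5-hydrogen atom transfer with oxidative cyclisation that converts hydroxyalkyl tetrahydrofurans and tetrahydropyrans into spiroketals. C5' is the only new stereocentre; because it is planar in 12, both C5' epimers of 10 give the same ion and the configuration is decided by the face on which O6' bonds. The controlling element is the C2' chain of ring A: with an early transition state, O6' should approach anti to it, which gives the isomer with both the C2' chain and the C7' methyl trans to the oxygen of the other ring. This bias is expected to be modest, so besides site selectivity the step needs chromatographic removal of the C5' epimer, which can be re-equilibrated with acid and separated again.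

Step 7
Reactants: 13 (2R,5S,7R)-2-(6-chlorohexyl)-7-methyl-1,6-dioxaspiro[4.4]nonane
Product: 14 (2R,5S,7R)-2-(6-iodohexyl)-7-methyl-1,6-dioxaspiro[4.4]nonane
Conditions: NaI (5 equiv), NaHCO3, butanone, reflux
Reagents that add atoms: sodium iodide, [Na+].[I-]
Why: Finkelstein halide exchange (SN2 at the primary carbon), driven by precipitation of NaCl. The bicarbonate buffer keeps traces of HI from opening the spiroketal, so C5' stays as separated.

Step 8
Reactants: 15 methyl 2,4-dimethoxy-6-methylbenzoate
Product: 16 methyl 2-(bromomethyl)-4,6-dimethoxybenzoate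
Conditions: NBS (1.05 equiv), AIBN (cat.), PhCF3, reflux, hν
Reagents that add atoms: N-bromosuccinimide, O=C1CCC(=O)N1Br
Why: Wohl–Ziegler bromination: a bromine atom abstracts the benzylic hydrogen and the benzyl radical takes bromine from Br2 held at low concentration. A non-polar solvent, light and one equivalent of reagent are used because ionic bromination of the dimethoxyarene ring is the competing path.

Step 9
Reactants: 16 methyl 2-(bromomethyl)-4,6-dimethoxybenzoate
Product: 17 methyl 2-formyl-4,6-dimethoxybenzoate
Conditions: N-methylmorpholine N-oxide (4 equiv), 4 Å MS, MeCN, 25 °C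
Reagents that add atoms: N-methylmorpholine N-oxide, C[N+]1([O-])CCOCC1
Why: Kornblum-type oxidation: the N-oxide oxygen displaces the benzylic bromide and the N-alkoxyammonium salt loses the amine by base-induced elimination to give the aldehyde. Room temperature avoids thermal lactonisation of 16.

Step 10
Reactants: 14 (2R,5S,7R)-2-(6-iodohexyl)-7-methyl-1,6-dioxaspiro[4.4]nonane; 17 methyl 2-formyl-4,6-dimethoxybenzoate
Product: 21 (3R)-5,7-dimethoxy-3-{6-[(2R,5S,7R)-7-methyl-1,6-dioxaspiro[4.4]nonan-2-yl]hexyl}-2-benzofuran-1(3H)-one, via bis(spiroketal-hexyl)zinc 18 (not isolated), via mixed alkyl(trimethylsilylmethyl)zinc 19 (not isolated), via benzylic hydroxy ester 20 (not isolated)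
Conditions: Et2Zn (neat), CuI (0.3 mol%), 50 °C, then vacuum; Zn(CH2SiMe3)2, Et2O; Ti(OiPr)4, (1S,2S)-1,2-bis(trifluoromethanesulfonamido)cyclohexane (8 mol%), 17 (slight excess), toluene, −20 °C; aq. NH4Cl, then silica
Reagents that add atoms: none
Why: Iodine–zinc exchange gives 18, which is redistributed with Zn(CH2SiMe3)2 to 19 so that the silylmethyl group stays on zinc and every spiroketal-bearing alkyl group can be transferred. Ti(OiPr)4 and the chiral bis(sulfonamide) form the catalyst for enantioselective organozinc addition to the Re face of 17, which sets C3 (R) independently of the remote spiroketal; alkoxide 20 then closes the five-membered lactone on the neighbouring methyl ester.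

## Compound list

1 | 1-bromo-5-chloropentane | ClCCCCCBr | starting material
2 | [(2S)-5-oxooxolan-2-yl]methyl 4-methylbenzenesulfonate | Cc1ccc(cc1)S(=O)(=O)OC[C@@H]1CCC(=O)O1 | starting material
3 | 5-chloropentylmagnesium bromide | ClCCCCC[Mg]Br | intermediate
4 | bromomagnesium bis(5-chloropentyl)cuprate | ClCCCCC[Cu-]CCCCCCl.[Mg+]Br | intermediate
5 | (5R)-5-(6-chlorohexyl)oxolan-2-one | ClCCCCCC[C@@H]1CCC(=O)O1 | intermediate
6 | but-3-en-1-ylmagnesium bromide | C=CCC[Mg]Br | starting material
7 | (5R)-2-(but-3-en-1-yl)-5-(6-chlorohexyl)oxolan-2-ol | ClCCCCCC[C@@H]1CCC(O)(CCC=C)O1 | intermediate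
8 | (2S,5R)-2-(but-3-en-1-yl)-5-(6-chlorohexyl)oxolane | ClCCCCCC[C@@H]1CC[C@H](CCC=C)O1 | intermediate
9 | 4-[(2R,5R)-5-(6-chlorohexyl)oxolan-2-yl]butan-2-one | ClCCCCCC[C@@H]1CC[C@H](CCC(C)=O)O1 | intermediate
10 | (2R)-4-[(2S,5R)-5-(6-chlorohexyl)oxolan-2-yl]butan-2-ol | ClCCCCCC[C@@H]1CC[C@H](CC[C@@H](C)O)O1 | intermediate
11 | (2R)-4-[(2R,5R)-5-(6-chlorohexyl)oxolan-2-yl]butan-2-yl hypoiodite | ClCCCCCC[C@@H]1CC[C@H](CC[C@@H](C)OI)O1 | intermediate
12 | (2R)-2-(6-chlorohexyl)-5-[(3R)-3-hydroxybutyl]-3,4-dihydro-2H-furan-1-ium | ClCCCCCC[C@@H]1CCC(CC[C@@H](C)O)=[O+]1 | intermediate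
13 | (2R,5S,7R)-2-(6-chlorohexyl)-7-methyl-1,6-dioxaspiro[4.4]nonane | ClCCCCCC[C@@H]1CC[C@]3(CC[C@@H](C)O3)O1 | intermediate
14 | (2R,5S,7R)-2-(6-iodohexyl)-7-methyl-1,6-dioxaspiro[4.4]nonane | ICCCCCC[C@@H]1CC[C@]3(CC[C@@H](C)O3)O1 | intermediate
15 | methyl 2,4-dimethoxy-6-methylbenzoate | COC(=O)c1c(C)cc(OC)cc1OC | starting material
16 | methyl 2-(bromomethyl)-4,6-dimethoxybenzoate | COC(=O)c1c(CBr)cc(OC)cc1OC | intermediate
17 | methyl 2-formyl-4,6-dimethoxybenzoate | COC(=O)c1c(C=O)cc(OC)cc1OC | intermediate
18 | bis{6-[(2R,5S,7R)-7-methyl-1,6-dioxaspiro[4.4]nonan-2-yl]hexyl}zinc | [Zn](CCCCCC[C@@H]1CC[C@]3(CC[C@@H](C)O3)O1)CCCCCC[C@@H]1CC[C@]3(CC[C@@H](C)O3)O1 | intermediate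
19 | {6-[(2R,5S,7R)-7-methyl-1,6-dioxaspiro[4.4]nonan-2-yl]hexyl}[(trimethylsilyl)methyl]zinc | C[Si](C)(C)C[Zn]CCCCCC[C@@H]1CC[C@]3(CC[C@@H](C)O3)O1 | intermediate
20 | methyl 2-{(1R)-1-hydroxy-7-[(2R,5S,7R)-7-methyl-1,6-dioxaspiro[4.4]nonan-2-yl]heptyl}-4,6-dimethoxybenzoate | COC(=O)c1c(OC)cc(OC)cc1[C@@H](CCCCCC[C@@H]2CC[C@]3(CC[C@@H](C)O3)O2)O | intermediate
21 | (3R)-5,7-dimethoxy-3-{6-[(2R,5S,7R)-7-methyl-1,6-dioxaspiro[4.4]nonan-2-yl]hexyl}-2-benzofuran-1(3H)-one | COc1cc(OC)c2c(c1)[C@@H](CCCCCC[C@@H]1CC[C@]3(CC[C@@H](C)O3)O1)OC2=O | target

## Step count and least certain steps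

Total step count: 10. Longest linear sequence: 8 steps (steps 1–7 and step 10); the arene branch (steps 8 and 9) joins in step 10.

**Step 6 (key step).** The most likely failure is poor facial selectivity at the planar C5': the C2' substituent sits across the ring oxygen and the tether can reach either face. Material can also be lost through β-fragmentation of the alkoxy radical, or C5' can be scrambled if the medium turns acidic. Fallback, from 5 back to 13, assembling ring B from a carbonyl at C5': (R)-but-3-yn-2-ol is silylated to tert-butyl{[(2R)-but-3-yn-2-yl]oxy}dimethylsilane F1. Its lithium acetylide is added to lactone 5 at −78 °C to give (2R,8R)-2-{[tert-butyl(dimethyl)silyl]oxy}-14-chloro-8-hydroxytetradec-3-yn-5-one F2. Hydrogenation over Pd/C gives (2R,8R)-2-{[tert-butyl(dimethyl)silyl]oxy}-14-chloro-8-hydroxytetradecan-5-one F3. Camphorsulfonic acid in methanol removes the silyl group and closes both ketal bonds, giving 13 together with (2R,5R,7R)-2-(6-chlorohexyl)-7-methyl-1,6-dioxaspiro[4.4]nonane F4, which are separated. This answers a failure of the C–H oxidation itself. It does not improve face selectivity, which in both cases is handled by separation and acid re-equilibration of F4.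

**Step 10.** The iodine–zinc exchange may be incomplete, or the enantioselectivity may be eroded by uncatalysed addition assisted by the coordinating ortho ester. Fallback, from 17 and 14 back to 20, setting C3 by reduction of a ketone: chlorite oxidation of 17 gives 3,5-dimethoxy-2-(methoxycarbonyl)benzoic acid F5, which is converted with ethanethiol and a carbodiimide into methyl 2-[(ethylsulfanyl)carbonyl]-4,6-dimethoxybenzoate F6. Zinc dust with LiCl inserts into 14 to give {6-[(2R,5S,7R)-7-methyl-1,6-dioxaspiro[4.4]nonan-2-yl]hexyl}zinc iodide F7. Fukuyama coupling of F6 and F7 with PdCl2(PPh3)2 gives methyl 2,4-dimethoxy-6-{7-[(2R,5S,7R)-7-methyl-1,6-dioxaspiro[4.4]nonan-2-yl]heptanoyl}benzoate F8. Asymmetric transfer hydrogenation with RuCl[(R,R)-TsDPEN](p-cymene) and HCO2Na should give 20, which lactonises to 21 as in step 10.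

**Step 5.** The long lipophilic ketone may be accepted poorly by the enzyme (low conversion), or discrimination between the two faces may be insufficient. Fallback, from 9 back to 10, by resolution: NaBH4 reduces 9 to a mixture of 10 and (2S)-4-[(2S,5R)-5-(6-chlorohexyl)oxolan-2-yl]butan-2-ol F9. Candida antarctica lipase B with vinyl acetate acylates the (2R) alcohol selectively to (2R)-4-[(2S,5R)-5-(6-chlorohexyl)oxolan-2-yl]butan-2-yl acetate F10, which is separated from F9 and cleaved with K2CO3 in methanol to 10. F9 is oxidised back to 9 and recycled.

**Step 1.** The organometallic may attack the lactone carbonyl (ring opening, double addition) faster than it displaces the tosylate. Fallback, from 2 back to 5, by epoxide opening: NaOMe in methanol converts 2 into methyl 3-[(2S)-oxiran-2-yl]propanoate F11 (methanolysis, then closure of the alkoxide onto the tosylate carbon). Grignard reagent 3 with catalytic CuI at −40 °C opens the epoxide at its methylene carbon to give methyl (4R)-10-chloro-4-hydroxydecanoate F12, which lactonises to 5 with a trace of acid.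

## Further compounds

F1 | step 6 | tert-butyl{[(2R)-but-3-yn-2-yl]oxy}dimethylsilane | C#C[C@@H](C)O[Si](C)(C)C(C)(C)C
F2 | step 6 | (2R,8R)-2-{[tert-butyl(dimethyl)silyl]oxy}-14-chloro-8-hydroxytetradec-3-yn-5-one | ClCCCCCC[C@@H](O)CCC(=O)C#C[C@@H](C)O[Si](C)(C)C(C)(C)C
F3 | step 6 | (2R,8R)-2-{[tert-butyl(dimethyl)silyl]oxy}-14-chloro-8-hydroxytetradecan-5-one | ClCCCCCC[C@@H](O)CCC(=O)CC[C@@H](C)O[Si](C)(C)C(C)(C)C
F4 | step 6 | (2R,5R,7R)-2-(6-chlorohexyl)-7-methyl-1,6-dioxaspiro[4.4]nonane | ClCCCCCC[C@@H]1CC[C@@]3(CC[C@@H](C)O3)O1
F5 | step 10 | 3,5-dimethoxy-2-(methoxycarbonyl)benzoic acid | COC(=O)c1c(C(=O)O)cc(OC)cc1OC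
F6 | step 10 | methyl 2-[(ethylsulfanyl)carbonyl]-4,6-dimethoxybenzoate | COC(=O)c1c(C(=O)SCC)cc(OC)cc1OC
F7 | step 10 | {6-[(2R,5S,7R)-7-methyl-1,6-dioxaspiro[4.4]nonan-2-yl]hexyl}zinc iodide | I[Zn]CCCCCC[C@@H]1CC[C@]3(CC[C@@H](C)O3)O1
F8 | step 10 | methyl 2,4-dimethoxy-6-{7-[(2R,5S,7R)-7-methyl-1,6-dioxaspiro[4.4]nonan-2-yl]heptanoyl}benzoate | COC(=O)c1c(cc(OC)cc1OC)C(=O)CCCCCC[C@@H]1CC[C@]3(CC[C@@H](C)O3)O1
F9 | step 5 | (2S)-4-[(2S,5R)-5-(6-chlorohexyl)oxolan-2-yl]butan-2-ol | ClCCCCCC[C@@H]1CC[C@H](CC[C@H](C)O)O1
F10 | step 5 | (2R)-4-[(2S,5R)-5-(6-chlorohexyl)oxolan-2-yl]butan-2-yl acetate | ClCCCCCC[C@@H]1CC[C@H](CC[C@@H](C)OC(C)=O)O1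
F11 | step 1 | methyl 3-[(2S)-oxiran-2-yl]propanoate | COC(=O)CC[C@H]1CO1
F12 | step 1 | methyl (4R)-10-chloro-4-hydroxydecanoate | COC(=O)CC[C@H](O)CCCCCCCl
A1 | alternative 1 | (3R)-5,7-dimethoxy-3-{(5E)-6-[(2S,5S,7R)-7-methyl-1,6-dioxaspiro[4.4]nonan-2-yl]hex-5-en-1-yl}-2-benzofuran-1(3H)-one | COc1cc(OC)c2c(c1)[C@@H](CCCC/C=C/[C@@H]1CC[C@]3(CC[C@@H](C)O3)O1)OC2=O
A2 | alternative 1 | (3R)-3-[(5R,6E,13R)-5,13-dihydroxy-10-oxotetradec-6-en-1-yl]-5,7-dimethoxy-2-benzofuran-1(3H)-one | COc1cc(OC)c2c(c1)[C@@H](CCCC[C@@H](O)/C=C/CCC(=O)CC[C@@H](C)O)OC2=O
A3 | alternative 2 | (3R)-7-hydroxy-5-methoxy-3-{6-[(2R,5S,7R)-7-methyl-1,6-dioxaspiro[4.4]nonan-2-yl]hexyl}-2-benzofuran-1(3H)-one | COc1cc(O)c2c(c1)[C@@H](CCCCCC[C@@H]1CC[C@]3(CC[C@@H](C)O3)O1)OC2=O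
A4 | alternative 2 | methyl (4R)-4-hydroxy-10-[(2R,5S,7R)-7-methyl-1,6-dioxaspiro[4.4]nonan-2-yl]dec-2-ynoate | COC(=O)C#C[C@H](O)CCCCCC[C@@H]1CC[C@]3(CC[C@@H](C)O3)O1
A5 | alternative 2 | 1,3-dimethoxy-1-(trimethylsilyloxy)buta-1,3-diene (mixture of 1E and 1Z isomers) | COC(=C)C=C(OC)O[Si](C)(C)C
A6 | alternative 3 | (3R)-5,7-dimethoxy-3-{6-[(2R,5S,7R)-7-methyl-8-oxo-1,6-dioxaspiro[4.4]nonan-2-yl]hexyl}-2-benzofuran-1(3H)-one | COc1cc(OC)c2c(c1)[C@@H](CCCCCC[C@@H]1CC[C@]3(CC(=O)[C@@H](C)O3)O1)OC2=O
A7 | alternative 3 | (3R)-3-{6-[(2R,5R)-5-{[(2R)-4-diazo-3-oxobutan-2-yl]oxy}oxolan-2-yl]hexyl}-5,7-dimethoxy-2-benzofuran-1(3H)-one | COc1cc(OC)c2c(c1)[C@@H](CCCCCC[C@@H]1CC[C@@H](O[C@H](C)C(=O)C=[N+]=[N-])O1)OC2=O
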